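**Plan**

1. Retrosynthesis cuts, in order: the seven benzyl ethers; the biaryl bond C2'–C8'' between ring B of the (2S)-flavanone half (locants C2–C8a, C1'–C6') and ring A of the flavone half (double-primed locants); the C2–C1' bond of the flavanone; the O1–C2 bond of a chromone.
2. Enabling feature: the bond lies ortho to O3' on ring B and ortho to O7'' on ring A (a 2,2'-biphenol). The 3'-hydroxyl has only one free ortho carbon, C2', because C4' carries O4'. C8'' (between O1'' and O7'', para to O5'') is the most nucleophilic carbon of the flavone and can be metalated selectively.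
3. Forward, flavone half: luteolin is perbenzylated, iodinated at C8'' and stannylated.
4. Forward, flavanone half: an arylboronic acid is added to 5,7-bis(benzyloxy)chromone under rhodium catalysis with a chiral bisphosphine, which sets C2 (S); the 3'-hydroxyl is then freed.
5. The two complete halves are joined by ligand coupling at tetravalent lead, the metal acting as a one-atom bridge from O3' to C8''; global hydrogenolysis ends the route.
6. Stereochemistry: C2 comes from the catalyst and then passes only through non-basic or weakly basic steps; the biaryl axis is not controlled.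

Key step: step 9

Remark: the target structure defines only C2 (S) and carries no descriptor for the hindered C2'–C8'' axis, so the axis is left uncontrolled and the (2S) compound is carried as whatever atropisomer mixture forms.

**Step 1**
Reactants: 1 luteolin
Product: 2 5,7,3',4'-tetra-O-benzylluteolin
Conditions: BnBr (6 equiv), K2CO3 (8 equiv), DMF, 80 °C
Reagents that add atoms: benzyl bromide BrCc1ccccc1
Why: Williamson etherification of all four phenoxides; the chelated 5-hydroxyl reacts last and is driven by heat and excess bromide, and no stereocentre is involved.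

**Step 2**
Reactants: 2 5,7,3',4'-tetra-O-benzylluteolin
Product: 3 8-iodo-5,7,3',4'-tetra-O-benzylluteolin
Conditions: NIS (1.1 equiv), TFA (0.2 equiv), CH2Cl2/MeCN, 0 °C to rt
Reagents that add atoms: N-iodosuccinimide O=C1CCC(=O)N1I
Why: Electrophilic aromatic iodination; C8 of ring A is ortho to O1 and O7 and para to O5 and is the known site of halogenation of 5,7-dialkoxyflavones, whereas C6 is flanked by two benzyloxy groups and ring B is deactivated by the pyranone.

**Step 3**
Reactants: 3 8-iodo-5,7,3',4'-tetra-O-benzylluteolin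
Product: 4 8-(tributylstannyl)-5,7,3',4'-tetra-O-benzylluteolin
Conditions: (Bu3Sn)2 (1.5 equiv), Pd(PPh3)4 (5 mol%), toluene, 110 °C
Reagents that add atoms: hexabutylditin CCCC[Sn](CCCC)(CCCC)[Sn](CCCC)(CCCC)CCCC
Why: Palladium-catalysed stannylation of an aryl iodide with a distannane (oxidative addition to zerovalent palladium, tin-to-palladium transmetalation, reductive elimination), which tolerates ketones and ethers and is used for 2,6-dialkoxyaryl iodides.

**Step 4**
Reactants: 5 2-(benzyloxy)-5-bromophenol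
Product: 6 1-(benzyloxy)-4-bromo-2-(methoxymethoxy)benzene
Conditions: MOMCl, iPr2NEt, CH2Cl2, 0 °C to rt
Reagents that add atoms: chloromethyl methyl ether COCCl
Why: Standard methoxymethylation of a phenol; the acetal is stable to the organolithium and to the aqueous rhodium step and can later be removed without touching benzyl ethers.

**Step 5**
Reactants: 6 1-(benzyloxy)-4-bromo-2-(methoxymethoxy)benzene
Product: 9 [4-(benzyloxy)-3-(methoxymethoxy)phenyl]boronic acid, via aryllithium 7 (not isolated), via lithium aryltriisopropoxyborate 8 (not isolated)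
Conditions: n-BuLi, THF, −78 °C; B(OiPr)3, −78 °C to rt; 1 M HCl, 0 °C
Reagents that add atoms: triisopropyl borate CC(C)OB(OC(C)C)OC(C)C; water O
Why: Bromine–lithium exchange at −78 °C is faster than any deprotonation, and trapping of the aryllithium with the borate followed by brief mild hydrolysis should give the boronic acid with the acetal intact.

**Step 6**
Reactants: 10 1-[2,4-bis(benzyloxy)-6-hydroxyphenyl]ethan-1-one
Product: 12 5,7-bis(benzyloxy)-4H-chromen-4-one, via enaminone 11 (not isolated)
Conditions: Me2NCH(OMe)2, toluene, 100 °C; then conc. HCl, CH2Cl2, 40 °C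
Reagents that add atoms: N,N-dimethylformamide dimethyl acetal COC(OC)N(C)C
Why: Condensation of the methyl ketone with the amide acetal gives the enaminone, and acid induces conjugate addition of the phenol and loss of dimethylamine to close the pyranone, a standard chromone synthesis.

**Step 7**
Reactants: 12 5,7-bis(benzyloxy)-4H-chromen-4-one; 9 [4-(benzyloxy)-3-(methoxymethoxy)phenyl]boronic acid
Product: 13 (2S)-5,7-bis(benzyloxy)-2-[4-(benzyloxy)-3-(methoxymethoxy)phenyl]chroman-4-one
Conditions: 9 (3 equiv), [RhCl(C2H4)2]2 (1.5 mol%), (S)-MeO-F12-BIPHEP [(S)-2,2'-bis[bis(3,4,5-trifluorophenyl)phosphino]-6,6'-dimethoxybiphenyl] (3.3 mol%), KOH (10 mol%), toluene/H2O 10:1, 30 °C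
Reagents that add atoms: none
Why: Hayashi–Miyaura type rhodium-catalysed asymmetric 1,4-addition, in which the aryl group passes from boron to a hydroxorhodium bisphosphine complex, inserts enantioface-selectively into the chromone C2=C3 bond and the rhodium enolate is hydrolysed; the electron-poor (S)-biaryl bisphosphine is the ligand class that activates chromones and, by the sense of induction of (S)-biaryl bisphosphines with cyclic enones, should set C2 as S.

**Step 8**
Reactants: 13 (2S)-5,7-bis(benzyloxy)-2-[4-(benzyloxy)-3-(methoxymethoxy)phenyl]chroman-4-one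
Product: 14 (2S)-5,7-bis(benzyloxy)-2-[4-(benzyloxy)-3-hydroxyphenyl]chroman-4-one
Conditions: 3 M HCl (aq), MeOH/THF 1:1, 45 °C
Reagents that add atoms: none
Why: Acid-catalysed acetal exchange removes only the methoxymethyl group; benzyl ethers survive and C2 should not be at risk because opening of the chromanone is a base-promoted process.

**Step 9**
Reactants: 4 8-(tributylstannyl)-5,7,3',4'-tetra-O-benzylluteolin; 14 (2S)-5,7-bis(benzyloxy)-2-[4-(benzyloxy)-3-hydroxyphenyl]chroman-4-one
Product: 16 (2S)-5,7-bis(benzyloxy)-2-{4-(benzyloxy)-2-[5,7-bis(benzyloxy)-2-(3,4-bis(benzyloxy)phenyl)-4-oxo-4H-chromen-8-yl]-3-hydroxyphenyl}chroman-4-one, via aryllead triacetate 15 (not isolated)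
Conditions: 4 (1.3 equiv), Pb(OAc)4 (1.25 equiv), Hg(OAc)2 (5 mol%), CHCl3, 40 °C; then 14 (1.0 equiv), pyridine (4 equiv), CHCl3, 60 °C
Reagents that add atoms: none
Why: Mercury-catalysed ipso-substitution of tin by Pb(OAc)4 turns stannane 4 into aryllead triacetate 15, an acetate of which is exchanged for the phenoxide of 14; the aryl(aryloxy)lead diacetate then undergoes ligand coupling through a cyclic transition state that delivers C8'' to the ortho carbon C2' with reduction of tetravalent to divalent lead, and the 2,4-cyclohexadienone formed tautomerises to phenol 16. The closest known reaction type is the Pinhey ortho-C-arylation of phenols with aryllead triacetates, which is precedented for 2,4,6-trialkoxyphenyllead triacetates and for phenols whose reacting ortho carbon is flanked by a bulky group, that is, for tetra-ortho-substituted biaryls. No ring is closed; lead only bridges O3' and C8'' as a one-atom temporary tether in the transition state. No new stereocentre is formed apart from the hindered C2'–C8'' axis, which is left uncontrolled, and C2 is untouched because pyridine is too weak a base to open the chromanone by beta-elimination. The step needs C- over O-arylation and C2' over C4' and C6' on ring B: the cyclic ligand coupling reaches only ortho carbons, and of these only C2' bears hydrogen, while attack at the benzyloxy-bearing C4' is disfavoured because the carbon is inductively deactivated towards this electrophilic aryl transfer and could not rearomatise. On the flavone half the site of bond formation (C8'', not C6'') is secured by the tin atom that steps 2 and 3 place at C8''.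

**Step 10**
Reactants: 16 (2S)-5,7-bis(benzyloxy)-2-{4-(benzyloxy)-2-[5,7-bis(benzyloxy)-2-(3,4-bis(benzyloxy)phenyl)-4-oxo-4H-chromen-8-yl]-3-hydroxyphenyl}chroman-4-one
Product: 17 (2S)-2-{2-[2-(3,4-dihydroxyphenyl)-5,7-dihydroxy-4-oxo-4H-chromen-8-yl]-3,4-dihydroxyphenyl}-5,7-dihydroxychroman-4-one (CNP0265600.1)
Conditions: H2 (1 atm), 10% Pd/C, THF/MeOH 1:1, rt
Reagents that add atoms: none
Why: Hydrogenolysis of the seven benzylic C–O bonds on palladium under neutral conditions at ambient pressure, which should leave the flavone double bond, both ketones and the C2 stereocentre untouched.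

**Compound list**

1 | luteolin, 2-(3,4-dihydroxyphenyl)-5,7-dihydroxy-4H-chromen-4-one | O=c1cc(-c2ccc(O)c(O)c2)oc2cc(O)cc(O)c12 | starting material
2 | 5,7,3',4'-tetra-O-benzylluteolin, 5,7-bis(benzyloxy)-2-[3,4-bis(benzyloxy)phenyl]-4H-chromen-4-one | O=c1cc(-c2ccc(OCc3ccccc3)c(OCc3ccccc3)c2)oc2cc(OCc3ccccc3)cc(OCc3ccccc3)c12 | intermediate
3 | 8-iodo-5,7,3',4'-tetra-O-benzylluteolin | O=c1cc(-c2ccc(OCc3ccccc3)c(OCc3ccccc3)c2)oc2c(I)c(OCc3ccccc3)cc(OCc3ccccc3)c12 | intermediate
4 | 8-(tributylstannyl)-5,7,3',4'-tetra-O-benzylluteolin | O=c1cc(-c2ccc(OCc3ccccc3)c(OCc3ccccc3)c2)oc2c([Sn](CCCC)(CCCC)CCCC)c(OCc3ccccc3)cc(OCc3ccccc3)c12 | intermediate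
5 | 2-(benzyloxy)-5-bromophenol | Oc1cc(Br)ccc1OCc1ccccc1 | starting material
6 | 1-(benzyloxy)-4-bromo-2-(methoxymethoxy)benzene | COCOc1cc(Br)ccc1OCc1ccccc1 | intermediate
7 | [4-(benzyloxy)-3-(methoxymethoxy)phenyl]lithium (not isolated) | [Li]c1ccc(OCc2ccccc2)c(OCOC)c1 | intermediate
8 | lithium [4-(benzyloxy)-3-(methoxymethoxy)phenyl]triisopropoxyborate (not isolated) | [Li+].CC(C)O[B-](OC(C)C)(OC(C)C)c1ccc(OCc2ccccc2)c(OCOC)c1 | intermediate
9 | [4-(benzyloxy)-3-(methoxymethoxy)phenyl]boronic acid | OB(O)c1ccc(OCc2ccccc2)c(OCOC)c1 | intermediate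
10 | 1-[2,4-bis(benzyloxy)-6-hydroxyphenyl]ethan-1-one | CC(=O)c1c(O)cc(OCc2ccccc2)cc1OCc1ccccc1 | starting material
11 | (E)-1-[2,4-bis(benzyloxy)-6-hydroxyphenyl]-3-(dimethylamino)prop-2-en-1-one (not isolated) | CN(C)/C=C/C(=O)c1c(O)cc(OCc2ccccc2)cc1OCc1ccccc1 | intermediate
12 | 5,7-bis(benzyloxy)-4H-chromen-4-one | O=c1ccoc2cc(OCc3ccccc3)cc(OCc3ccccc3)c12 | intermediate
13 | (2S)-5,7-bis(benzyloxy)-2-[4-(benzyloxy)-3-(methoxymethoxy)phenyl]chroman-4-one | O=C1C[C@@H](c2ccc(OCc3ccccc3)c(OCOC)c2)Oc2cc(OCc3ccccc3)cc(OCc3ccccc3)c21 | intermediate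
14 | (2S)-5,7-bis(benzyloxy)-2-[4-(benzyloxy)-3-hydroxyphenyl]chroman-4-one | O=C1C[C@@H](c2ccc(OCc3ccccc3)c(O)c2)Oc2cc(OCc3ccccc3)cc(OCc3ccccc3)c21 | intermediate
15 | {5,7-bis(benzyloxy)-2-[3,4-bis(benzyloxy)phenyl]-4-oxo-4H-chromen-8-yl}lead triacetate (not isolated) | O=c1cc(-c2ccc(OCc3ccccc3)c(OCc3ccccc3)c2)oc2c([Pb](OC(C)=O)(OC(C)=O)OC(C)=O)c(OCc3ccccc3)cc(OCc3ccccc3)c12 | intermediate
16 | (2S)-5,7-bis(benzyloxy)-2-{4-(benzyloxy)-2-[5,7-bis(benzyloxy)-2-(3,4-bis(benzyloxy)phenyl)-4-oxo-4H-chromen-8-yl]-3-hydroxyphenyl}chroman-4-one | O=C1C[C@@H](c2ccc(OCc3ccccc3)c(O)c2-c2c(OCc3ccccc3)cc(OCc3ccccc3)c3c(=O)cc(-c4ccc(OCc5ccccc5)c(OCc5ccccc5)c4)oc23)Oc2cc(OCc3ccccc3)cc(OCc3ccccc3)c21 | intermediate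
17 | (2S)-2-{2-[2-(3,4-dihydroxyphenyl)-5,7-dihydroxy-4-oxo-4H-chromen-8-yl]-3,4-dihydroxyphenyl}-5,7-dihydroxychroman-4-one | O=C1C[C@@H](c2ccc(O)c(O)c2-c2c(O)cc(O)c3c(=O)cc(-c4ccc(O)c(O)c4)oc23)Oc2cc(O)cc(O)c21 | target

**Summary**

Total steps: 10. Longest linear sequence: 6 steps (steps 4, 5, 7, 8, 9, 10).

**Steps most likely to fail**

Step 9. Ligand coupling at the doubly flanked C2' may be slower than transfer of acetate from lead to the phenol ring or than protodeplumbation, and attack at the benzyloxy-bearing C4' may compete. The fallback is a Suzuki–Miyaura coupling with the halogen on ring B; it sets out from iodide 3 and acetophenone 10 and comes back to the route at 17. Iodide 3 would be converted by Miyaura borylation (B2pin2, PdCl2(dppf), KOAc, dioxane, 90 °C) into 8-(pinacolboryl)-5,7,3',4'-tetra-O-benzylluteolin F1. Commercial 2-bromo-3-hydroxy-4-methoxybenzaldehyde would be demethylated (BBr3, CH2Cl2) to 2-bromo-3,4-dihydroxybenzaldehyde F2 and benzylated (BnBr, K2CO3, DMF) to 3,4-bis(benzyloxy)-2-bromobenzaldehyde F3. Claisen–Schmidt condensation of F3 with 10 (KOH, EtOH/THF) should give the 2'-hydroxychalcone F4, which would be cyclised (NaOAc, EtOH, reflux) to the racemic 2'-bromoflavanone F5. F5 would be resolved by chromatography on a chiral stationary phase to the (2S)-2'-bromoflavanone F6. Coupling of F6 with F1 (Pd(OAc)2, SPhos, anhydrous K3PO4, toluene, 90 °C) should give the octabenzyl ether F7, and hydrogenolysis of F7 (H2, Pd/C) leads to 17.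

Step 7. Insertion of the electron-rich, peri-alkoxylated chromone may be slow, the boronic acid may protodeboronate, and enantiopurity may erode through reversible opening of the chromanone in the aqueous medium. The fallback is a racemic synthesis with kinetic resolution; it sets out from acetophenone 10 and comes back at 13. Commercial 4-(benzyloxy)-3-hydroxybenzaldehyde would be methoxymethylated (MOMCl, iPr2NEt) to 4-(benzyloxy)-3-(methoxymethoxy)benzaldehyde F8. Condensation of F8 with 10 (KOH, EtOH) should give the 2'-hydroxychalcone F9, which would be cyclised (NaOAc, EtOH, reflux) to the racemic flavanone F10. Noyori-type asymmetric transfer hydrogenation (RuCl(p-cymene)[(R,R)-TsDPEN], HCO2H/Et3N, EtOAc) should reduce the (2R)-ketone to the cis-(2R,4R)-flavan-4-ol F11 and leave the (2S)-ketone 13, which is separated by chromatography.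

Step 10. The flavone C2''=C3'' bond may be over-reduced, or cleavage of the hindered benzyl ethers may stall through catalyst poisoning by traces of tin, lead or mercury. The fallback is a non-reductive Lewis-acid debenzylation; it sets out from 16 and comes back at 17 directly. Compound 16 would be treated with BCl3 and pentamethylbenzene as cation scavenger in CH2Cl2 at −78 °C, followed by a methanol quench. No new compound arises (entry F0).

**Further compounds**

F1 | step 9 | 8-(4,4,5,5-tetramethyl-1,3,2-dioxaborolan-2-yl)-5,7,3',4'-tetra-O-benzylluteolin | O=c1cc(-c2ccc(OCc3ccccc3)c(OCc3ccccc3)c2)oc2c(B3OC(C)(C)C(C)(C)O3)c(OCc3ccccc3)cc(OCc3ccccc3)c12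
F2 | step 9 | 2-bromo-3,4-dihydroxybenzaldehyde | O=Cc1ccc(O)c(O)c1Br
F3 | step 9 | 3,4-bis(benzyloxy)-2-bromobenzaldehyde | O=Cc1ccc(OCc2ccccc2)c(OCc2ccccc2)c1Br
F4 | step 9 | (E)-1-[2,4-bis(benzyloxy)-6-hydroxyphenyl]-3-[3,4-bis(benzyloxy)-2-bromophenyl]prop-2-en-1-one | O=C(/C=C/c1ccc(OCc2ccccc2)c(OCc2ccccc2)c1Br)c1c(O)cc(OCc2ccccc2)cc1OCc1ccccc1
F5 | step 9 | racemic 5,7-bis(benzyloxy)-2-[3,4-bis(benzyloxy)-2-bromophenyl]chroman-4-one | O=C1CC(c2ccc(OCc3ccccc3)c(OCc3ccccc3)c2Br)Oc2cc(OCc3ccccc3)cc(OCc3ccccc3)c21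
F6 | step 9 | (2S)-5,7-bis(benzyloxy)-2-[3,4-bis(benzyloxy)-2-bromophenyl]chroman-4-one | O=C1C[C@@H](c2ccc(OCc3ccccc3)c(OCc3ccccc3)c2Br)Oc2cc(OCc3ccccc3)cc(OCc3ccccc3)c21
F7 | step 9 | (2S)-5,7-bis(benzyloxy)-2-{3,4-bis(benzyloxy)-2-[5,7-bis(benzyloxy)-2-(3,4-bis(benzyloxy)phenyl)-4-oxo-4H-chromen-8-yl]phenyl}chroman-4-one | O=C1C[C@@H](c2ccc(OCc3ccccc3)c(OCc3ccccc3)c2-c2c(OCc3ccccc3)cc(OCc3ccccc3)c3c(=O)cc(-c4ccc(OCc5ccccc5)c(OCc5ccccc5)c4)oc23)Oc2cc(OCc3ccccc3)cc(OCc3ccccc3)c21
F8 | step 7 | 4-(benzyloxy)-3-(methoxymethoxy)benzaldehyde | COCOc1cc(C=O)ccc1OCc1ccccc1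
F9 | step 7 | (E)-1-[2,4-bis(benzyloxy)-6-hydroxyphenyl]-3-[4-(benzyloxy)-3-(methoxymethoxy)phenyl]prop-2-en-1-one | COCOc1cc(/C=C/C(=O)c2c(O)cc(OCc3ccccc3)cc2OCc2ccccc2)ccc1OCc1ccccc1
F10 | step 7 | racemic 5,7-bis(benzyloxy)-2-[4-(benzyloxy)-3-(methoxymethoxy)phenyl]chroman-4-one | O=C1CC(c2ccc(OCc3ccccc3)c(OCOC)c2)Oc2cc(OCc3ccccc3)cc(OCc3ccccc3)c21
F11 | step 7 | (2R,4R)-5,7-bis(benzyloxy)-2-[4-(benzyloxy)-3-(methoxymethoxy)phenyl]chroman-4-ol | O[C@@H]1C[C@H](c2ccc(OCc3ccccc3)c(OCOC)c2)Oc2cc(OCc3ccccc3)cc(OCc3ccccc3)c21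
F0 | step 10 | none | none
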